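## Plan

- Retrosynthesis: once the two silyl groups are removed, the pyridine bonds N2–C1 and C3–C4 and the ring-fusion bond C4a–C7a are cut together, giving a silyl-capped 1,6-diynone and a dienyl nitrile.
- Enabling feature: the pyridine (N2, dienyl chain on C3, hydrogen on C1 and C4) is fused at C4a–C7a to a cyclopentanone whose remaining atoms C5–C6–C7 are the three-atom tether of a 1,6-diyne. A nitrile supplies N2 and C3.
- The diynone is cut at the C7–alkynyl bond (thioester alkynylation) and at C5–C6 (Mukaiyama aldol of an alkynyl keto ester). The nitrile is cut at its two C=C bonds (Wittig, Horner–Wadsworth–Emmons).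
- Forward: the acyclic chain is assembled first and the nitrile separately; both rings then close in one cobalt-catalysed [2+2+2] step, and fluoride removes the silyl groups.
- Stereochemistry: C5 and C6 are set together in the [Cu(t-Bu-box)](OTf)2-catalysed aldol and carry no hydrogen, so they cannot epimerise later. The side-chain centre comes from (S)-2-methylbutan-1-ol, and both E-alkenes come from stabilised-ylide olefinations.

Key step: step 11

Assumption (remark on the chemistry): the sense of induction known for [Cu(t-Bu-box)](OTf)2 with pyruvate esters (the (S,S)-ligand directing attack to the si face of the ketone) is taken to hold for the alkynyl keto ester, so the (R,R)-ligand is specified; if the sense proved opposite, the (S,S)-ligand would be used with no other change.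

## Route

Step 1
Reactants: 1 ethynyltrimethylsilane; 2 dimethyl oxalate
Product: 4 methyl 2-oxo-4-(trimethylsilyl)but-3-ynoate, via lithium trimethylsilylacetylide 3 (not isolated)
Conditions: n-BuLi, THF, −78 °C; cannulate into 2 (threefold excess), THF, −78 °C; AcOH quench at −78 °C
Reagents that add atoms: none
Why: Acylation of a lithium acetylide with an excess of the diester at low temperature should stop at the keto ester, because the tetrahedral adduct persists until the cold acidic quench.

Step 2
Reactants: 5 methyl 2-methoxypropanoate (racemic)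
Product: 6 S-ethyl 2-methoxypropanethioate (racemic)
Conditions: AlMe3, EtSH, CH2Cl2, 0 °C to rt
Reagents that add atoms: ethanethiol, CCS
Why: Me2AlSEt formed in the flask should convert the methyl ester directly into the thiol ester (aluminium thiolate transesterification), driven by formation of the strong Al–O bond.

Step 3
Reactants: 6 S-ethyl 2-methoxypropanethioate
Product: 8 (E)-1-(ethylsulfanyl)-2-methoxy-1-[(trimethylsilyl)oxy]prop-1-ene, via lithium enolate 7 (not isolated)
Conditions: LiN(i-Pr)2 (commercial solution), THF, −78 °C; TMSCl, −78 °C to rt; pentane, filtration, distillation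
Reagents that add atoms: chlorotrimethylsilane, C[Si](C)(C)Cl
Why: Kinetic enolisation should give the lithium enolate held in a five-membered chelate between the enolate oxygen and the α-methoxy group, and O-silylation (silyl ketene acetal formation) fixes that geometry while erasing the racemic stereocentre.

Step 4
Reactants: 4 methyl 2-oxo-4-(trimethylsilyl)but-3-ynoate; 8 (E)-1-(ethylsulfanyl)-2-methoxy-1-[(trimethylsilyl)oxy]prop-1-ene
Product: 10 methyl (2R,3S)-4-(ethylsulfanyl)-2-hydroxy-3-methoxy-3-methyl-4-oxo-2-[(trimethylsilyl)ethynyl]butanoate, via silyl ether 9 (not isolated)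
Conditions: [Cu((R,R)-t-Bu-box)](OTf)2 (20 mol%, from Cu(OTf)2 and 2,2'-(propane-2,2-diyl)bis[(4R)-4-tert-butyl-4,5-dihydrooxazole]), CH2Cl2, −78 °C; then dilute aqueous HCl, THF, rt
Reagents that add atoms: none
Why: Proposed new method: the keto ester should bind the Lewis-acidic divalent copper centre through both carbonyl oxygens in a square-planar chelate whose tert-butyl group shields one ketone face, so the ketene acetal attacks the re face in an open transition state (C2 becomes R) with its methyl group placed as the methyl of a propionate ketene acetal is in the syn-selective series (C3 becomes S), and silyl transfer to the aldolate then frees the catalyst; the closest known reaction is the [Cu(t-Bu-box)](OTf)2-catalysed Mukaiyama aldol addition of α-monosubstituted silyl ketene thioacetals to pyruvate esters, which has not been shown for a fully substituted α-alkoxy ketene acetal that creates two adjacent tetrasubstituted carbons.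

Step 5
Reactants: 10 methyl (2R,3S)-4-(ethylsulfanyl)-2-hydroxy-3-methoxy-3-methyl-4-oxo-2-[(trimethylsilyl)ethynyl]butanoate
Product: 11 methyl (2R,3S)-4-(ethylsulfanyl)-3-methoxy-3-methyl-4-oxo-2-[(triethylsilyl)oxy]-2-[(trimethylsilyl)ethynyl]butanoate
Conditions: TESOTf, 2,6-lutidine, CH2Cl2, 0 °C to rt
Reagents that add atoms: triethylsilyl trifluoromethanesulfonate, CC[Si](CC)(CC)OS(=O)(=O)C(F)(F)F
Why: A silyl triflate with a hindered pyridine base is reactive enough to silylate a crowded tertiary alcohol (silyl ether formation), and the ether blocks retro-aldol cleavage and later oxa-Michael closure.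

Step 6
Reactants: 11 methyl (2R,3S)-4-(ethylsulfanyl)-3-methoxy-3-methyl-4-oxo-2-[(triethylsilyl)oxy]-2-[(trimethylsilyl)ethynyl]butanoate
Product: 12 methyl (2R,3S)-4-(ethylsulfanyl)-2-ethynyl-3-methoxy-3-methyl-4-oxo-2-[(triethylsilyl)oxy]butanoate
Conditions: K2CO3 (20 mol%), MeOH, 0 °C, short reaction time
Reagents that add atoms: none
Why: Methoxide-catalysed protodesilylation of an alkynylsilane is fast at 0 °C, whereas the tertiary triethylsilyl ether and the thioester on a fully substituted carbon should react much more slowly.

Step 7
Reactants: 12 methyl (2R,3S)-4-(ethylsulfanyl)-2-ethynyl-3-methoxy-3-methyl-4-oxo-2-[(triethylsilyl)oxy]butanoate; 1 ethynyltrimethylsilane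
Product: 13 methyl (2R,3S)-2-ethynyl-3-methoxy-3-methyl-4-oxo-2-[(triethylsilyl)oxy]-6-(trimethylsilyl)hex-5-ynoate
Conditions: PdCl2(dppf) (cat.), P(2-furyl)3 (cat.), CuI (stoichiometric), Et3N, DMF, 50 °C, fivefold excess of the silylacetylene
Reagents that add atoms: none
Why: In this Fukuyama-type thioester–alkyne coupling, zerovalent palladium inserts into the C–S bond with help from thiophilic CuI and the copper acetylide of ethynyltrimethylsilane delivers the alkynyl group, while the methyl ester is inert and the large excess of the silylacetylene should outcompete the hindered alkyne of the substrate.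

Step 8
Reactants: 14 (S)-2-methylbutan-1-ol
Product: 15 (S)-2-methylbutanal
Conditions: TEMPO (cat.), KBr (cat.), NaOCl, NaHCO3, CH2Cl2/H2O, 0 °C
Reagents that add atoms: none
Why: The buffered two-phase oxoammonium (Anelli) oxidation stops at the aldehyde and is mild enough to leave the α-stereocentre intact.

Step 9
Reactants: 15 (S)-2-methylbutanal
Product: 16 (2E,4S)-2,4-dimethylhex-2-enal
Conditions: Ph3P=C(Me)CHO, toluene, 90 °C
Reagents that add atoms: 2-(triphenylphosphoranylidene)propanal, CC(C=O)=P(c1ccccc1)(c1ccccc1)c1ccccc1
Why: A Wittig reaction with a stabilised formyl ylide should give the E trisubstituted enal under neutral conditions that do not enolise the aldehyde.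

Step 10
Reactants: 16 (2E,4S)-2,4-dimethylhex-2-enal
Product: 17 (2E,4E,6S)-4,6-dimethylocta-2,4-dienenitrile
Conditions: (EtO)2P(O)CH2CN, NaH, THF, 0 °C; then the enal, 0 °C to rt; chromatographic removal of any 2Z isomer
Reagents that add atoms: diethyl (cyanomethyl)phosphonate, CCOP(=O)(CC#N)OCC
Why: The Horner–Wadsworth–Emmons reaction of the preformed phosphonate anion should favour the E-alkene, and the absence of free base protects the γ-stereocentre from vinylogous enolisation.

Step 11
Reactants: 13 methyl (2R,3S)-2-ethynyl-3-methoxy-3-methyl-4-oxo-2-[(triethylsilyl)oxy]-6-(trimethylsilyl)hex-5-ynoate; 17 (2E,4E,6S)-4,6-dimethylocta-2,4-dienenitrile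
Product: 18 methyl (5R,6S)-3-[(1E,3E,5S)-3,5-dimethylhepta-1,3-dien-1-yl]-6-methoxy-6-methyl-7-oxo-5-[(triethylsilyl)oxy]-1-(trimethylsilyl)-6,7-dihydro-5H-cyclopenta[c]pyridine-5-carboxylate
Conditions: CpCo(CO)2 (20 mol%), degassed toluene, reflux, visible-light irradiation, nitrile in fivefold excess, slow addition of the diynone to catalyst and nitrile
Reagents that add atoms: none
Why: Loss of CO from CpCo(CO)2 (monovalent cobalt) under light lets the CpCo fragment bind both alkynes of the diynone and couple them oxidatively to a bicyclic cobaltacyclopentadiene (trivalent cobalt), which forms C4a–C7a. The nitrile then coordinates through nitrogen, its carbon inserts into the unhindered Co–C4 bond (C3–C4), and C–N reductive elimination at the silyl-bearing carbon (N2–C1) releases the pyridine and the CpCo fragment. The closest known reaction is the CpCo-catalysed cocyclotrimerisation of α,ω-diynes with nitriles to ring-fused pyridines, which alkenyl nitriles undergo at C≡N only. The cyclopentanone closes by alkyne–alkyne oxidative cyclisation across the C5–C6–C7 tether, helped by its two fully substituted carbons, and the pyridine closes by the formal [4+2] union of the cobaltacycle with C≡N. No stereocentre is formed, and C5, C6 and the side-chain centre carry through unchanged. The step needs N to bond to C1 and needs C≡N to react in preference to the diene and to a second diyne: the trimethylsilyl cap blocks C–C bond formation at C1, excess nitrile with slow diyne addition suppresses self-trimerisation, and the silyl ether prevents oxa-Michael closure onto the ynone.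

Step 12
Reactants: 18 methyl (5R,6S)-3-[(1E,3E,5S)-3,5-dimethylhepta-1,3-dien-1-yl]-6-methoxy-6-methyl-7-oxo-5-[(triethylsilyl)oxy]-1-(trimethylsilyl)-6,7-dihydro-5H-cyclopenta[c]pyridine-5-carboxylate
Product: 19 methyl (5R,6S)-3-[(1E,3E,5S)-3,5-dimethylhepta-1,3-dien-1-yl]-5-hydroxy-6-methoxy-6-methyl-7-oxo-6,7-dihydro-5H-cyclopenta[c]pyridine-5-carboxylate
Conditions: TBAF, AcOH, THF, 0 °C to rt
Reagents that add atoms: none
Why: Fluoride should cleave both the activated 2-pyridyl C–Si bond (protodesilylation) and the Si–O bond, and the acetic acid buffer keeps the tertiary alkoxide from opening the β-hydroxy ketone by retro-aldol.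

## Compound list

1 | ethynyltrimethylsilane | C#C[Si](C)(C)C | starting material
2 | dimethyl oxalate | COC(=O)C(=O)OC | starting material
3 | lithium trimethylsilylacetylide (formed in the flask) | [Li]C#C[Si](C)(C)C | intermediate
4 | methyl 2-oxo-4-(trimethylsilyl)but-3-ynoate | COC(=O)C(=O)C#C[Si](C)(C)C | intermediate
5 | methyl 2-methoxypropanoate (racemic) | COC(C)C(=O)OC | starting material
6 | S-ethyl 2-methoxypropanethioate (racemic) | CCSC(=O)C(C)OC | intermediate
7 | lithium (E)-1-(ethylsulfanyl)-2-methoxyprop-1-en-1-olate (formed in the flask) | C/C(OC)=C(/O[Li])SCC | intermediate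
8 | (E)-1-(ethylsulfanyl)-2-methoxy-1-[(trimethylsilyl)oxy]prop-1-ene | C/C(OC)=C(/O[Si](C)(C)C)SCC | intermediate
9 | methyl (2R,3S)-4-(ethylsulfanyl)-3-methoxy-3-methyl-4-oxo-2-[(trimethylsilyl)ethynyl]-2-[(trimethylsilyl)oxy]butanoate (formed in the flask) | CCSC(=O)[C@@](C)(OC)[C@@](O[Si](C)(C)C)(C(=O)OC)C#C[Si](C)(C)C | intermediate
10 | methyl (2R,3S)-4-(ethylsulfanyl)-2-hydroxy-3-methoxy-3-methyl-4-oxo-2-[(trimethylsilyl)ethynyl]butanoate | CCSC(=O)[C@@](C)(OC)[C@@](O)(C(=O)OC)C#C[Si](C)(C)C | intermediate
11 | methyl (2R,3S)-4-(ethylsulfanyl)-3-methoxy-3-methyl-4-oxo-2-[(triethylsilyl)oxy]-2-[(trimethylsilyl)ethynyl]butanoate | CCSC(=O)[C@@](C)(OC)[C@@](O[Si](CC)(CC)CC)(C(=O)OC)C#C[Si](C)(C)C | intermediate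
12 | methyl (2R,3S)-4-(ethylsulfanyl)-2-ethynyl-3-methoxy-3-methyl-4-oxo-2-[(triethylsilyl)oxy]butanoate | CCSC(=O)[C@@](C)(OC)[C@@](O[Si](CC)(CC)CC)(C(=O)OC)C#C | intermediate
13 | methyl (2R,3S)-2-ethynyl-3-methoxy-3-methyl-4-oxo-2-[(triethylsilyl)oxy]-6-(trimethylsilyl)hex-5-ynoate | C[Si](C)(C)C#CC(=O)[C@@](C)(OC)[C@@](O[Si](CC)(CC)CC)(C(=O)OC)C#C | intermediate
14 | (S)-2-methylbutan-1-ol | CC[C@H](C)CO | starting material
15 | (S)-2-methylbutanal | CC[C@H](C)C=O | intermediate
16 | (2E,4S)-2,4-dimethylhex-2-enal | CC[C@H](C)/C=C(C)/C=O | intermediate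
17 | (2E,4E,6S)-4,6-dimethylocta-2,4-dienenitrile | CC[C@H](C)/C=C(C)/C=C/C#N | intermediate
18 | methyl (5R,6S)-3-[(1E,3E,5S)-3,5-dimethylhepta-1,3-dien-1-yl]-6-methoxy-6-methyl-7-oxo-5-[(triethylsilyl)oxy]-1-(trimethylsilyl)-6,7-dihydro-5H-cyclopenta[c]pyridine-5-carboxylate | CC[C@H](C)/C=C(C)/C=C/c1cc2c(c([Si](C)(C)C)n1)C(=O)[C@@](C)(OC)[C@@]2(O[Si](CC)(CC)CC)C(=O)OC | intermediate
19 | methyl (5R,6S)-3-[(1E,3E,5S)-3,5-dimethylhepta-1,3-dien-1-yl]-5-hydroxy-6-methoxy-6-methyl-7-oxo-6,7-dihydro-5H-cyclopenta[c]pyridine-5-carboxylate | CC[C@H](C)/C=C(C)/C=C/c1cc2c(cn1)C(=O)[C@@](C)(OC)[C@@]2(O)C(=O)OC | target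

## Step count and risks

Total step count: 12. Longest linear sequence: 8 steps (steps 2, 3, 4, 5, 6, 7, 11 and 12, from methyl 2-methoxypropanoate).

Steps most likely to fail:

1. Step 4 (proposed new method). The two faces of the fully substituted ketene acetal may be poorly differentiated, and silyl transfer to the crowded copper aldolate may be too slow for turnover. The fallback sets out from 4 and 8 and uses known chemistry: a TiCl4-promoted Mukaiyama aldol addition (stoichiometric Lewis acid, CH2Cl2, −78 °C), which is established for joining fully substituted silyl ketene acetals to α-keto esters. After the diastereomers are separated on silica this should give the racemic hydroxy thioester F1, whose enantiomers are then separated by preparative chromatography on a chiral stationary phase. The (2R,3S) enantiomer is compound 10, where the route is rejoined.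

2. Step 11. The alkenes of the dienyl nitrile or a second diyne molecule may compete for the cobaltacycle, and light or heat may scramble the diene geometry. The fallback sets out from 13 and runs the same CpCo(CO)2 cocyclisation with diethyl (cyanomethyl)phosphonate, a simple unconjugated nitrile that can be used in large excess, to give the picolyl phosphonate F2. A Horner–Wadsworth–Emmons reaction of F2 with enal 16 (LiN(SiMe3)2, THF, −78 to 0 °C) then joins the side chain after ring formation and forms the E-alkene next to the pyridine, coming back to the route at 18.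

3. Step 7. Oxidative addition into the neopentyl-like thioester may be slow, and the substrate's own terminal alkyne may be acylated in competition. The fallback sets out from 12 and replaces the palladium coupling by a Weinreb ketone synthesis. Aminolysis of the thioester with ClMgN(OMe)Me (from MeNHOMe·HCl and i-PrMgCl, THF, −20 °C) should give the Weinreb amide F3; the thioester is expected to react before the shielded methyl ester. Addition of lithium trimethylsilylacetylide 3 (excess, THF, −78 °C) then stops at the chelated tetrahedral adduct and should give the ynone on work-up, rejoining the route at 13.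

Further compounds
F1 | step 4 | racemic methyl (2R*,3S*)-4-(ethylsulfanyl)-2-hydroxy-3-methoxy-3-methyl-4-oxo-2-[(trimethylsilyl)ethynyl]butanoate | CCSC(=O)[C@@](C)(OC)[C@@](O)(C(=O)OC)C#C[Si](C)(C)C.CCSC(=O)[C@](C)(OC)[C@](O)(C(=O)OC)C#C[Si](C)(C)C
F2 | step 11 | methyl (5R,6S)-3-[(diethoxyphosphoryl)methyl]-6-methoxy-6-methyl-7-oxo-5-[(triethylsilyl)oxy]-1-(trimethylsilyl)-6,7-dihydro-5H-cyclopenta[c]pyridine-5-carboxylate | CCOP(=O)(Cc1cc2c(c([Si](C)(C)C)n1)C(=O)[C@@](C)(OC)[C@@]2(O[Si](CC)(CC)CC)C(=O)OC)OCC
F3 | step 7 | methyl (2R,3S)-2-ethynyl-3-methoxy-4-[methoxy(methyl)amino]-3-methyl-4-oxo-2-[(triethylsilyl)oxy]butanoate | CON(C)C(=O)[C@@](C)(OC)[C@@](O[Si](CC)(CC)CC)(C(=O)OC)C#C
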